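**Retrosynthetic overview**

- Feature: in the cyclohexenone ring (C1–C6) fused to the oxirane (C4, C5, O), the segment C7–C1(=C2)–C6(=O) is a 2-(acetoxymethyl)enone. This is the allylically transposed, primary form of a Morita–Baylis–Hillman (MBH) acetate, so C7 can begin as the CH2 terminus of a vinyl ketone.
- Endgame, read backwards: target ⇐ desilylation ⇐ 1,3-shift of acetate from C2 to C7 ⇐ acetylation ⇐ 2-methylene-3-hydroxy epoxycyclohexanone.
- Key disconnection C1–C2: phosphine-catalysed intramolecular MBH reaction of an acyclic cis-oxirane that carries the vinyl ketone (C6) and an α-silyloxy aldehyde (C2) on the same side.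
- Precursor ⇐ Sharpless epoxidation (C4, C5) ⇐ CBS reduction (C3) ⇐ vinyllithium/aldehyde union (C3–C4) ⇐ hydroalumination–iodination ⇐ asymmetric alkynylation of farnesal (C1′).
- Ring order: oxirane first (acyclic stage), six-membered carbocycle second (key step).

Key step: step 16

Remark on numbering and abbreviations: the ring numbering of the target is used for all intermediates: C1 (carries C7H2OAc), C2, C3 (carbinol), C4 (quaternary oxirane carbon), C5 (oxirane CH), C6 (C=O), side chain C1′–C12′. R = (1E,5E)-2,6,10-trimethylundeca-1,5,9-trien-1-yl (C2′–C12′); TBS = tert-butyldimethylsilyl; PMB = 4-methoxybenzyl.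

Assumption: (R,R)-ProPhenol is taken to deliver the alkynylzinc to the aldehyde face that gives the (S)-carbinol; if the sense proves opposite, the (S,S)-ligand is used and nothing else changes.

**Route**

Step 1
Reactants: 1 (2E,6E)-farnesol
Product: 2 (2E,6E)-farnesal [(2E,6E)-3,7,11-trimethyldodeca-2,6,10-trienal]
Conditions: MnO2 (15 equiv), CH2Cl2, rt
Reagents that add atoms: none
Why: Allylic oxidation with activated MnO2 is selective for the primary allylic alcohol and should leave the 2E geometry and the isolated alkenes intact.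

Step 2
Reactants: 2 (2E,6E)-farnesal; 3 methyl propiolate
Product: 4 methyl (4S,5E,9E)-4-hydroxy-6,10,14-trimethylpentadeca-5,9,13-trien-2-ynoate
Conditions: (R,R)-ProPhenol (0.1 equiv), Me2Zn (3 equiv), toluene, 4 °C
Reagents that add atoms: none
Why: Zinc–ProPhenol asymmetric alkynylation (Trost) of an enal with methyl propiolate; the chiral dinuclear zinc alkynylide differentiates the aldehyde faces and sets C1′ as (S).

Step 3
Reactants: 4 methyl (4S,5E,9E)-4-hydroxy-6,10,14-trimethylpentadeca-5,9,13-trien-2-ynoate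
Product: 5 methyl (4S,5E,9E)-4-(tert-butyldimethylsilyloxy)-6,10,14-trimethylpentadeca-5,9,13-trien-2-ynoate
Conditions: TBSOTf, 2,6-lutidine, CH2Cl2, −78 °C
Reagents that add atoms: tert-butyldimethylsilyl trifluoromethanesulfonate, CC(C)(C)[Si](C)(C)OS(=O)(=O)C(F)(F)F
Why: Silylation with the silyl triflate and a non-nucleophilic base is fast at low temperature, which avoids base-induced isomerisation of the γ-hydroxy ynoate; no stereocentre is touched.

Step 4
Reactants: 5 methyl (4S,5E,9E)-4-(tert-butyldimethylsilyloxy)-6,10,14-trimethylpentadeca-5,9,13-trien-2-ynoate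
Product: 6 (4S,5E,9E)-4-(tert-butyldimethylsilyloxy)-6,10,14-trimethylpentadeca-5,9,13-trien-2-yn-1-ol
Conditions: i-Bu2AlH (2.5 equiv), CH2Cl2, −78 °C; Rochelle salt
Reagents that add atoms: none
Why: 1,2-Reduction of the ynoate with DIBAL-H at low temperature gives the propargylic alcohol needed as directing group, without conjugate reduction.

Step 5
Reactants: 6 (4S,5E,9E)-4-(tert-butyldimethylsilyloxy)-6,10,14-trimethylpentadeca-5,9,13-trien-2-yn-1-ol
Product: 8 (2Z,4S,5E,9E)-4-(tert-butyldimethylsilyloxy)-3-iodo-6,10,14-trimethylpentadeca-2,5,9,13-tetraen-1-ol, via alkenylalanate 7 (not isolated)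
Conditions: NaAlH2(OCH2CH2OMe)2 (Red-Al), THF, 0 °C; EtOAc; then I2, −78 °C
Reagents that add atoms: iodine, II
Why: Hydroxyl-directed trans-hydroalumination (hydride to C5, aluminium to C4 in a five-membered chelate) followed by iodinolysis with retention places iodine on C4 cis to C6, which fixes the later cis relation of C3 and C6; the low temperature should suppress β-elimination of the C1′ silyloxy group.

Step 6
Reactants: 8 (2Z,4S,5E,9E)-4-(tert-butyldimethylsilyloxy)-3-iodo-6,10,14-trimethylpentadeca-2,5,9,13-tetraen-1-ol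
Product: 9 4-methoxybenzyl ether of 8 (PMBO–C6H2–C5H=C4(I)–C1′H(OTBS)–R; iodine cis to C6)
Conditions: NaH, PMBCl, n-Bu4NI (cat.), THF–DMF, 0 °C
Reagents that add atoms: 4-methoxybenzyl chloride, COc1ccc(CCl)cc1
Why: Williamson etherification; a benzyl-type ether is chosen because a silyl group on O–C6 would migrate to C4 (1,4 O→C retro-Brook shift) in the cis γ-silyloxy vinyllithium of the next step.

Step 7
Reactants: 9 4-methoxybenzyl ether of 8; 10 (tert-butyldimethylsilyloxy)acetaldehyde
Product: 12 C3-epimeric allylic alcohols TBSO–C2H2–C3H(OH)–C4(=C5H–C6H2OPMB)–C1′H(OTBS)–R (C3 cis to C6; 1′S), via vinyllithium 11 (not isolated)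
Conditions: t-BuLi (2.1 equiv), Et2O, −78 °C; then 10
Reagents that add atoms: none
Why: Iodine–lithium exchange with retention of alkene geometry and 1,2-addition to the aldehyde form the C3–C4 bond; C3 arises unselectively and is corrected in steps 8 and 9.

Step 8
Reactants: 12 C3-epimeric allylic alcohols
Product: 13 enone TBSO–C2H2–C3(=O)–C4(=C5H–C6H2OPMB)–C1′H(OTBS)–R (C3 cis to C6; 1′S)
Conditions: Dess–Martin periodinane, NaHCO3, CH2Cl2, 0 °C to rt
Reagents that add atoms: none
Why: Buffered Dess–Martin oxidation converts both C3 epimers into one α′-silyloxy enone without disturbing the C4=C5 geometry.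

Step 9
Reactants: 13 enone
Product: 14 allylic alcohol TBSO–C2H2–C3H(OH)–C4(=C5H–C6H2OPMB)–C1′H(OTBS)–R with C3 configured as in the target (3R in this compound; 1′S)
Conditions: (R)-Me-CBS oxazaborolidine (0.2 equiv), catecholborane, toluene, −78 °C
Reagents that add atoms: none
Why: Corey–Bakshi–Shibata reduction; the fully substituted alkenyl carbon C4 acts as the large group and CH2OTBS as the small one, so the (R)-catalyst should deliver hydride to the face that gives the C3 configuration of the target, and catecholborane leaves the polyene untouched.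

Step 10
Reactants: 14 allylic alcohol
Product: 15 tris-silyl ether TBSO–C2H2–C3H(OTBS)–C4(=C5H–C6H2OPMB)–C1′H(OTBS)–R
Conditions: TBSOTf, 2,6-lutidine, CH2Cl2, −78 to 0 °C
Reagents that add atoms: tert-butyldimethylsilyl trifluoromethanesulfonate, CC(C)(C)[Si](C)(C)OS(=O)(=O)C(F)(F)F
Why: Silylation of the hindered secondary allylic alcohol with the silyl triflate; the C3 configuration is retained.

Step 11
Reactants: 15 tris-silyl ether
Product: 16 primary allylic alcohol TBSO–C2H2–C3H(OTBS)–C4(=C5H–C6H2OH)–C1′H(OTBS)–R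
Conditions: DDQ, CH2Cl2–pH 7 buffer, 0 °C
Reagents that add atoms: none
Why: Oxidative cleavage of the PMB ether with DDQ spares silyl ethers and isolated alkenes and frees the alcohol that directs the epoxidation.

Step 12
Reactants: 16 primary allylic alcohol
Product: 17 epoxy alcohol TBSO–C2H2–C3H(OTBS)–C4(oxirane)[C1′H(OTBS)R]–C5H(oxirane)–C6H2OH (C3 and C6 cis on the oxirane; C4 and C5 as in the target)
Conditions: Ti(OiPr)4 (1.0 equiv), L-(+)-DET (1.2 equiv), t-BuOOH, 4 Å MS, CH2Cl2, −20 °C
Reagents that add atoms: tert-butyl hydroperoxide, CC(C)(C)OO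
Why: Sharpless asymmetric epoxidation; only the allylic alkene C4=C5 reacts, and L-(+)-diethyl tartrate, the enantiomer that gives (2S,3S)-epoxygeraniol from geraniol, should deliver oxygen to the face that makes C5 (S) in this compound and C4 as in the target.

Step 13
Reactants: 17 epoxy alcohol; 18 vinylmagnesium bromide
Product: 20 C6-epimeric vinyl carbinols TBSO–C2H2–C3H(OTBS)–C4(oxirane)[C1′H(OTBS)R]–C5H(oxirane)–C6H(OH)–CH=CH2, via epoxy aldehyde 19 (not isolated)
Conditions: (COCl)2, DMSO, THF, −78 °C; Et3N; then 18 (5 equiv), −78 °C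
Reagents that add atoms: none
Why: One-pot Swern oxidation and Grignard addition (Ireland protocol) avoids isolating the sensitive α,β-epoxy aldehyde; the C6 carbinol centre forms unselectively and is removed in step 15.

Step 14
Reactants: 20 C6-epimeric vinyl carbinols
Product: 21 diol HO–C2H2–C3H(OTBS)–C4(oxirane)[C1′H(OTBS)R]–C5H(oxirane)–C6H(OH)–CH=CH2
Conditions: HF·pyridine, pyridine, THF, 0 °C
Reagents that add atoms: none
Why: Buffered HF·pyridine should cleave the unhindered primary silyl ether on C2 well before the two hindered secondary ones, without silyl migration or oxirane opening.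

Step 15
Reactants: 21 diol
Product: 22 keto aldehyde O=C2H–C3H(OTBS)–C4(oxirane)[C1′H(OTBS)R]–C5H(oxirane)–C6(=O)–C1H=C7H2 (the MBH precursor)
Conditions: Dess–Martin periodinane (3 equiv), NaHCO3, CH2Cl2, 0 °C to rt
Reagents that add atoms: none
Why: Double Dess–Martin oxidation gives the aldehyde and the vinyl ketone in one operation under near-neutral conditions that should not epimerise C3.

Step 16
Reactants: 22 keto aldehyde
Product: 25 2-methylene-3-hydroxy epoxycyclohexanone C1(=C7H2)–C2H(OH)–C3H(OTBS)–C4(oxirane)[C1′H(OTBS)R]–C5H(oxirane)–C6(=O) (2,3-trans epimer drawn; its C2 epimer is carried along), via phosphonium enolate 23 (not isolated), via phosphonium aldolate 24 (not isolated)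
Conditions: PMe3 (0.3 equiv), t-AmOH–CH2Cl2 (1:4), 0.01 M, 0 °C to rt
Reagents that add atoms: none
Why: PMe3 adds reversibly to the unsubstituted terminus C7 of the vinyl ketone to give enolate 23, whose carbon C1 attacks the aldehyde C2 to give aldolate 24; proton transfer from C1–H, helped by the alcohol cosolvent, and loss of PMe3 restore the C1=C7 alkene. The closest known reaction type is the trialkylphosphine-catalysed intramolecular Morita–Baylis–Hillman cyclisation of enone aldehydes. The six-membered carbocycle closes in a 6-(enolendo)-exo-trig mode, with the enolate C6=C1 inside the new ring and the aldehyde C=O outside. The new stereocentre C2 is set under substrate control by the neighbouring C3–OTBS group, but it need not be controlled because the later allylic shift makes C2 an sp2 carbon. The step needs phosphine attack at C7 only and ring closure in preference to Rauhut–Currier oligomerisation; the unhindered CH2 terminus, the cis-oxirane that holds C3 and C6 on one side, and high dilution secure this. The neutral, weakly basic catalyst should leave the oxirane, the polyene and the C3 centre untouched.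

Step 17
Reactants: 25 2-methylene-3-hydroxy epoxycyclohexanone
Product: 26 C2 acetate of 25 (secondary allylic acetate; exocyclic C1=C7H2 retained)
Conditions: Ac2O, pyridine, DMAP (cat.), CH2Cl2, 0 °C
Reagents that add atoms: acetic anhydride, CC(=O)OC(C)=O
Why: Acylation of the secondary allylic alcohol; either C2 epimer is acetylated and no other free hydroxyl is present.

Step 18
Reactants: 26 C2 acetate
Product: 28 bis-TBS ether of the target (AcO–C7H2 on C1; C1=C2; C3–OTBS; C1′–OTBS), via allylammonium acetate 27 (not isolated)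
Conditions: DABCO (0.5 equiv), THF, rt
Reagents that add atoms: none
Why: Amine-catalysed 1,3-transposition of a Baylis–Hillman acetate: DABCO adds to C7 with SN2′ loss of acetate from C2 (either epimer), and acetate returns at C7 by SN2 displacement of the ammonium group, giving the more stable endocyclic trisubstituted enone.

Step 19
Reactants: 28 bis-TBS ether of the target
Product: 29 target CNP0137670.2, [(1R,5S,6R)-5-hydroxy-6-[(1S,2E,6E)-1-hydroxy-3,7,11-trimethyldodeca-2,6,10-trien-1-yl]-2-oxo-7-oxabicyclo[4.1.0]hept-3-en-3-yl]methyl acetate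
Conditions: HF·pyridine, pyridine, THF, 0 °C to rt
Reagents that add atoms: none
Why: Fluoride-mediated cleavage of the two secondary silyl ethers under weakly acidic conditions, which the allylic acetate and the epoxy enone should tolerate better than basic fluoride sources.

**Compound list**

1 | (2E,6E)-farnesol | CC(C)=CCC/C(C)=C/CC/C(C)=C/CO | starting material
2 | (2E,6E)-farnesal | CC(C)=CCC/C(C)=C/CC/C(C)=C/C=O | intermediate
3 | methyl propiolate | C#CC(=O)OC | starting material
4 | methyl (4S,5E,9E)-4-hydroxy-6,10,14-trimethylpentadeca-5,9,13-trien-2-ynoate | COC(=O)C#C[C@@H](O)/C=C(\C)CC/C=C(\C)CCC=C(C)C | intermediate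
5 | methyl (4S,5E,9E)-4-(tert-butyldimethylsilyloxy)-6,10,14-trimethylpentadeca-5,9,13-trien-2-ynoate | COC(=O)C#C[C@@H](O[Si](C)(C)C(C)(C)C)/C=C(\C)CC/C=C(\C)CCC=C(C)C | intermediate
6 | (4S,5E,9E)-4-(tert-butyldimethylsilyloxy)-6,10,14-trimethylpentadeca-5,9,13-trien-2-yn-1-ol | OCC#C[C@@H](O[Si](C)(C)C(C)(C)C)/C=C(\C)CC/C=C(\C)CCC=C(C)C | intermediate
7 | sodium alkenylalanate (five-membered O–C6–C5=C4–Al chelate, Al on C4) | [Na+].COCCO[Al-]1(OCCOC)OCC=C1[C@@H](O[Si](C)(C)C(C)(C)C)/C=C(\C)CC/C=C(\C)CCC=C(C)C | intermediate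
8 | (2Z,4S,5E,9E)-4-(tert-butyldimethylsilyloxy)-3-iodo-6,10,14-trimethylpentadeca-2,5,9,13-tetraen-1-ol | OC/C=C(\I)[C@@H](O[Si](C)(C)C(C)(C)C)/C=C(\C)CC/C=C(\C)CCC=C(C)C | intermediate
9 | 4-methoxybenzyl ether of 8 | COc1ccc(COC/C=C(\I)[C@@H](O[Si](C)(C)C(C)(C)C)/C=C(\C)CC/C=C(\C)CCC=C(C)C)cc1 | intermediate
10 | (tert-butyldimethylsilyloxy)acetaldehyde | CC(C)(C)[Si](C)(C)OCC=O | starting material
11 | C4 vinyllithium from 9 | COc1ccc(COC/C=C(\[Li])[C@@H](O[Si](C)(C)C(C)(C)C)/C=C(\C)CC/C=C(\C)CCC=C(C)C)cc1 | intermediate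
12 | C3-epimeric allylic alcohols (C3–OH; C6–OPMB; C3 cis to C6) | CC(C)(C)[Si](C)(C)OCC(O)/C(=C\COCc1ccc(OC)cc1)[C@@H](O[Si](C)(C)C(C)(C)C)/C=C(\C)CC/C=C(\C)CCC=C(C)C | intermediate
13 | enone (C3 ketone; C6–OPMB) | CC(C)(C)[Si](C)(C)OCC(=O)/C(=C\COCc1ccc(OC)cc1)[C@@H](O[Si](C)(C)C(C)(C)C)/C=C(\C)CC/C=C(\C)CCC=C(C)C | intermediate
14 | allylic alcohol with C3 as in the target (3R here) | CC(C)(C)[Si](C)(C)OC[C@H](O)/C(=C\COCc1ccc(OC)cc1)[C@@H](O[Si](C)(C)C(C)(C)C)/C=C(\C)CC/C=C(\C)CCC=C(C)C | intermediate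
15 | tris-TBS ether with C6–OPMB | CC(C)(C)[Si](C)(C)OC[C@H](O[Si](C)(C)C(C)(C)C)/C(=C\COCc1ccc(OC)cc1)[C@@H](O[Si](C)(C)C(C)(C)C)/C=C(\C)CC/C=C(\C)CCC=C(C)C | intermediate
16 | primary allylic alcohol (C6–OH) | CC(C)(C)[Si](C)(C)OC[C@H](O[Si](C)(C)C(C)(C)C)/C(=C\CO)[C@@H](O[Si](C)(C)C(C)(C)C)/C=C(\C)CC/C=C(\C)CCC=C(C)C | intermediate
17 | epoxy alcohol (oxirane C4–C5; C6–OH) | CC(C)(C)[Si](C)(C)OC[C@H](O[Si](C)(C)C(C)(C)C)[C@@]1([C@@H](O[Si](C)(C)C(C)(C)C)/C=C(\C)CC/C=C(\C)CCC=C(C)C)O[C@H]1CO | intermediate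
18 | vinylmagnesium bromide | C=C[Mg]Br | starting material
19 | epoxy aldehyde (C6 = CHO) | CC(C)(C)[Si](C)(C)OC[C@H](O[Si](C)(C)C(C)(C)C)[C@@]1([C@@H](O[Si](C)(C)C(C)(C)C)/C=C(\C)CC/C=C(\C)CCC=C(C)C)O[C@H]1C=O | intermediate
20 | C6-epimeric vinyl carbinols | CC(C)(C)[Si](C)(C)OC[C@H](O[Si](C)(C)C(C)(C)C)[C@@]1([C@@H](O[Si](C)(C)C(C)(C)C)/C=C(\C)CC/C=C(\C)CCC=C(C)C)O[C@H]1C(O)C=C | intermediate
21 | diol (C2–OH primary; C6–OH allylic) | OC[C@H](O[Si](C)(C)C(C)(C)C)[C@@]1([C@@H](O[Si](C)(C)C(C)(C)C)/C=C(\C)CC/C=C(\C)CCC=C(C)C)O[C@H]1C(O)C=C | intermediate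
22 | keto aldehyde, the MBH precursor | O=C[C@H](O[Si](C)(C)C(C)(C)C)[C@@]1([C@@H](O[Si](C)(C)C(C)(C)C)/C=C(\C)CC/C=C(\C)CCC=C(C)C)O[C@H]1C(=O)C=C | intermediate
23 | phosphonium enolate (PMe3 on C7) | O=C[C@H](O[Si](C)(C)C(C)(C)C)[C@@]1([C@@H](O[Si](C)(C)C(C)(C)C)/C=C(\C)CC/C=C(\C)CCC=C(C)C)O[C@H]1C([O-])=CC[P+](C)(C)C | intermediate
24 | phosphonium aldolate (ring closed; alkoxide on C2) | C[P+](C)(C)CC1[C@@H]([O-])[C@H](O[Si](C)(C)C(C)(C)C)[C@@]2([C@@H](O[Si](C)(C)C(C)(C)C)/C=C(\C)CC/C=C(\C)CCC=C(C)C)O[C@H]2C1=O | intermediate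
25 | 2-methylene-3-hydroxy epoxycyclohexanone (2,3-trans epimer drawn) | C=C1[C@@H](O)[C@H](O[Si](C)(C)C(C)(C)C)[C@@]2([C@@H](O[Si](C)(C)C(C)(C)C)/C=C(\C)CC/C=C(\C)CCC=C(C)C)O[C@H]2C1=O | intermediate
26 | C2 acetate of 25 | C=C1[C@@H](OC(C)=O)[C@H](O[Si](C)(C)C(C)(C)C)[C@@]2([C@@H](O[Si](C)(C)C(C)(C)C)/C=C(\C)CC/C=C(\C)CCC=C(C)C)O[C@H]2C1=O | intermediate
27 | allylammonium acetate (DABCO on C7; C1=C2) | CC(=O)[O-].C1CN2CC[N+]1(CC2)CC1=C[C@H](O[Si](C)(C)C(C)(C)C)[C@@]2([C@@H](O[Si](C)(C)C(C)(C)C)/C=C(\C)CC/C=C(\C)CCC=C(C)C)O[C@H]2C1=O | intermediate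
28 | bis-TBS ether of the target | CC(=O)OCC1=C[C@H](O[Si](C)(C)C(C)(C)C)[C@@]2([C@@H](O[Si](C)(C)C(C)(C)C)/C=C(\C)CC/C=C(\C)CCC=C(C)C)O[C@H]2C1=O | intermediate
29 | CNP0137670.2 | CC(=O)OCC1=C[C@H](O)[C@@]2([C@@H](O)/C=C(\C)CC/C=C(\C)CCC=C(C)C)O[C@H]2C1=O | target

**Step count**

Total: 19 steps. Longest linear sequence: 19 steps (farnesol to target; methyl propiolate, the silyloxyacetaldehyde and vinylmagnesium bromide are bought).

**Steps most likely to fail**

Step 16 (key MBH closure). The zwitterionic enolate may add to a second vinyl ketone (Rauhut–Currier oligomerisation), or the aldol closure may be slow enough for C3 to epimerise through enolisation of the α-silyloxy aldehyde. Fallback: a stoichiometric Michael–aldol/elimination sequence that forms the same C1–C2 bond. It sets out from 22. PhSeLi (THF, −78 °C) adds to C7 and the lithium enolate closes onto C2 to give the selanylmethyl aldol F1. H2O2/pyridine (CH2Cl2, 0 °C) gives the selenoxide F2, which undergoes syn-elimination towards C1–H at or below room temperature and returns to the route at 25.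

Step 12 (Sharpless epoxidation). Both substituents on C4 are branched and silylated, so oxygen transfer may be slow, and the reagent may be mismatched with the two allylic stereocentres, which would erode face selectivity. Fallback: substrate-directed epoxidation at an earlier, less hindered stage. It sets out from 14. Ti(OiPr)4/t-BuOOH without tartrate (CH2Cl2, −20 to 0 °C) epoxidises C4=C5 under direction of the free C3–OH. With C6 cis to C3, the A(1,3)-minimised conformer (C3–H eclipsing the alkene) should lead to the threo epoxy alcohol F3, which is the relative configuration required. TBSOTf/2,6-lutidine gives the silyl ether F4, and DDQ returns to the route at 17.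

Step 18 (acetate transposition). The amine or acetate may deprotonate C3 (γ to the ketone), leading to oxirane opening and aromatisation, or the sequence may stall at the ammonium salt. Fallback: a halide route that avoids amine bases. It sets out from 25 (step 17 is skipped). NBS/Me2S (CH2Cl2, 0 °C) converts the allylic alcohol by SN2′ into the 2-(bromomethyl)enone F5 (alkene C1=C2), and AgOAc (CH2Cl2–MeCN, rt) displaces bromide to return to the route at 28.

**Further compounds**

F1 | step 16 | selanylmethyl aldol (PhSe on C7; C1–H; C2–OH) | c1ccccc1[Se]CC1[C@@H](O)[C@H](O[Si](C)(C)C(C)(C)C)[C@@]2([C@@H](O[Si](C)(C)C(C)(C)C)/C=C(\C)CC/C=C(\C)CCC=C(C)C)O[C@H]2C1=O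
F2 | step 16 | selenoxide of F1 | O=[Se](c1ccccc1)CC1[C@@H](O)[C@H](O[Si](C)(C)C(C)(C)C)[C@@]2([C@@H](O[Si](C)(C)C(C)(C)C)/C=C(\C)CC/C=C(\C)CCC=C(C)C)O[C@H]2C1=O
F3 | step 12 | epoxy alcohol with free C3–OH and C6–OPMB | CC(C)(C)[Si](C)(C)OC[C@H](O)[C@@]1([C@@H](O[Si](C)(C)C(C)(C)C)/C=C(\C)CC/C=C(\C)CCC=C(C)C)O[C@H]1COCc1ccc(OC)cc1
F4 | step 12 | C3 TBS ether of F3 | CC(C)(C)[Si](C)(C)OC[C@H](O[Si](C)(C)C(C)(C)C)[C@@]1([C@@H](O[Si](C)(C)C(C)(C)C)/C=C(\C)CC/C=C(\C)CCC=C(C)C)O[C@H]1COCc1ccc(OC)cc1
F5 | step 18 | 2-(bromomethyl)enone (Br on C7; C1=C2; both TBS ethers kept) | BrCC1=C[C@H](O[Si](C)(C)C(C)(C)C)[C@@]2([C@@H](O[Si](C)(C)C(C)(C)C)/C=C(\C)CC/C=C(\C)CCC=C(C)C)O[C@H]2C1=O
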